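**Plan**

1. Numbering used throughout (as in dione 16): C1 = OMe bridgehead, C2 = carbinol carbon, C3 = enol-ether carbon, C4 = vinylic CH, C5 = allyl bridgehead, C6 = CHMe, C7 = CHAr, C8 = bridging C=O.
2. Retrosynthesis: the silyl ether and the C2–OH go back to a C2 ketone, then C4–C5 is cut to give a cyclopentanone carrying a 2-methoxyacryloyl group on C1. Further cuts are C1–OMe, C1–C2 (Claisen), C5–allyl and C6–Me (cuprate addition and enolate trapping), and C7–aryl (cuprate addition to enone 3).
3. Enabling feature: in the target C4 (β-carbon of the C3 enol ether) and C5 (α-carbon of the C8 ketone) are both donor carbons. Carrying C2 as a ketone turns C3=C4 into a 2-methoxy enone and reverses the polarity of C4; the helper ketone is reduced afterwards. C8 can enolise only toward C5 (C1 is quaternary), and only C4 offers hydrogens for re-forming C3=C4.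
4. Forward: the purchased five-membered ring is substituted at C7, then C6/C5, then C1. The six-membered ring C8–C1–C2–C3–C4–C5 is then closed across it to give the bicyclo[3.2.1]octane.
5. Stereochemistry: C7 comes from (S)-3 by anti addition, C6 is set anti to the C7 aryl group, and C1 is set by hydroxylation anti to that aryl group. C5 is forced by the bridge, and C2 is set by hydride delivery on the C8 side of the bicycle.

Key step: step 9

Remark: both enantiomers of 4-(tert-butyldimethylsilyloxy)cyclopent-2-en-1-one are taken as commercial. "Ar" below means 3-methoxy-4-(triisopropylsilyloxy)phenyl.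

**Step 1**
Reactants: 1 4-bromo-2-methoxyphenol
Product: 2 (4-bromo-2-methoxyphenoxy)tri(propan-2-yl)silane
Conditions: TIPSCl, imidazole, DMF, 0 °C → rt
Reagents that add atoms: chlorotri(propan-2-yl)silane (TIPSCl), CC(C)[Si](Cl)(C(C)C)C(C)C
Why: Imidazole-mediated O-silylation of the phenol should give an aryl TIPS ether that withstands the organometallic, amide-base and Lewis-acid steps and is removable with fluoride at the end (silyl protection).

**Step 2**
Reactants: 2 (4-bromo-2-methoxyphenoxy)tri(propan-2-yl)silane; 3 (4S)-4-[(tert-butyldimethylsilyl)oxy]cyclopent-2-en-1-one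
Product: 5 (3R,4S)-3-Ar-4-[(tert-butyldimethylsilyl)oxy]cyclopentan-1-one, via arylmagnesium bromide 4 (not isolated)
Conditions: Mg, THF, reflux; then CuBr·SMe2 (10 mol %), 3, THF, −78 → −30 °C; aq. NH4Cl
Reagents that add atoms: none
Why: Copper-catalysed conjugate addition of the aryl Grignard reagent to the 4-silyloxycyclopentenone should occur anti to the OTBS group, which sets C7 from the purchased stereocentre.

**Step 3**
Reactants: 5 (3R,4S)-3-Ar-4-[(tert-butyldimethylsilyl)oxy]cyclopentan-1-one
Product: 6 (4S)-4-Ar-cyclopent-2-en-1-one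
Conditions: DBU, CH2Cl2, 0 °C, short contact
Reagents that add atoms: none
Why: E1cB β-elimination of silanolate through the C5-side enolate should deliver the 4-arylcyclopentenone, with brief cold base exposure chosen so that the doubly activated γ-hydrogen at C7 is not removed.

**Step 4**
Reactants: 6 (4S)-4-Ar-cyclopent-2-en-1-one
Product: 8 (2S,3R,4S)-4-Ar-3-methyl-2-(prop-2-en-1-yl)cyclopentan-1-one, via lithium enolate 7 (not isolated)
Conditions: Me2CuLi (from MeLi, CuI), Et2O, −78 °C; then allyl iodide, HMPA, THF, −78 → −20 °C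
Reagents that add atoms: lithium dimethylcuprate, [Li+].C[Cu-]C; allyl iodide (3-iodoprop-1-ene), C=CCI
Why: Gilman cuprate 1,4-addition anti to the C7 aryl group should set C6, and the regiodefined enolate should be allylated anti to the new methyl group (conjugate addition with enolate trapping), the C5 configuration being of no consequence later.

**Step 5**
Reactants: 8 (2S,3R,4S)-4-Ar-3-methyl-2-(prop-2-en-1-yl)cyclopentan-1-one; 9 methyl 2,2-dimethoxypropanoate
Product: 10 (2S,3R,4R,5S)-3-Ar-2-(2,2-dimethoxypropanoyl)-4-methyl-5-(prop-2-en-1-yl)cyclopentan-1-one (drawn as diketone, largely enolised)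
Conditions: LiN(SiMe3)2 (2.2 equiv), THF, −78 → 0 °C; then AcOH
Reagents that add atoms: none
Why: Crossed Claisen condensation with the non-enolisable, inductively activated ketal ester should occur at the CH2 side (C1) because only that product is held as a stabilised diketonate, and the dimethyl ketal masks the later 2-methoxyacryloyl unit against Michael chemistry.

**Step 6**
Reactants: 10 (2S,3R,4R,5S)-3-Ar-2-(2,2-dimethoxypropanoyl)-4-methyl-5-(prop-2-en-1-yl)cyclopentan-1-one
Product: 12 (2S,3S,4R,5S)-3-Ar-2-(2,2-dimethoxypropanoyl)-2-hydroxy-4-methyl-5-(prop-2-en-1-yl)cyclopentan-1-one, via potassium enolate 11 (not isolated)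
Conditions: KN(SiMe3)2, THF, −78 °C; then 2-(benzenesulfonyl)-3-phenyloxaziridine, −78 → −40 °C; AcOH
Reagents that add atoms: 2-(benzenesulfonyl)-3-phenyloxaziridine (Davis oxaziridine), O=S(=O)(N1OC1c1ccccc1)c1ccccc1
Why: Davis hydroxylation of the diketone enolate should deliver oxygen to the C1 face opposite the vicinal C7 aryl group, which places the acyl chain cis to the aryl group as the bridged target requires and leaves the allyl double bond untouched.

**Step 7**
Reactants: 12 (2S,3S,4R,5S)-3-Ar-2-(2,2-dimethoxypropanoyl)-2-hydroxy-4-methyl-5-(prop-2-en-1-yl)cyclopentan-1-one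
Product: 13 (2S,3S,4R,5S)-3-Ar-2-(2,2-dimethoxypropanoyl)-2-methoxy-4-methyl-5-(prop-2-en-1-yl)cyclopentan-1-one
Conditions: MeI, Ag2O, MeCN, 40 °C, dark
Reagents that add atoms: iodomethane, CI
Why: Purdie methylation should alkylate the acidic tertiary hydroxyl under nearly neutral conditions that avoid alkoxide-triggered retro-Claisen cleavage or α-ketol rearrangement of the 2-hydroxy-1,3-diketone.

**Step 8**
Reactants: 13 (2S,3S,4R,5S)-3-Ar-2-(2,2-dimethoxypropanoyl)-2-methoxy-4-methyl-5-(prop-2-en-1-yl)cyclopentan-1-one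
Product: 14 (2S,3S,4R,5S)-3-Ar-2-methoxy-2-(2-methoxyprop-2-enoyl)-4-methyl-5-(prop-2-en-1-yl)cyclopentan-1-one
Conditions: TMSOTf, iPr2NEt, CH2Cl2, −20 → 0 °C; aq. NaHCO3
Reagents that add atoms: none
Why: In this silyl triflate/amine ketal-to-enol-ether elimination TMSOTf should ionise the ketal and the hindered amine should remove a proton from the only neighbouring carbon that bears hydrogens (the C4 methyl group), while closure of any transient C5 silyl enol ether onto the C3 oxocarbenium ion would be a disfavoured 5-(enolendo)-exo-trig process.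

**Step 9**
Reactants: 14 (2S,3S,4R,5S)-3-Ar-2-methoxy-2-(2-methoxyprop-2-enoyl)-4-methyl-5-(prop-2-en-1-yl)cyclopentan-1-one
Product: 16 (1S,5R,6R,7S)-7-Ar-1,3-dimethoxy-6-methyl-5-(prop-2-en-1-yl)bicyclo[3.2.1]oct-3-ene-2,8-dione, via bicyclic lithium enolate 15 (not isolated)
Conditions: LiN(SiMe3)2, THF, −78 → −40 °C; then PhS(Cl)=NtBu, −78 °C
Reagents that add atoms: none
Why: LiN(SiMe3)2 should remove the only α-hydrogen of the C8 ketone (C1 is quaternary and the C2 carbonyl has none) and the C5 enolate should add to C4, the unsubstituted β-carbon of the 2-methoxy enone, to give enolate 15; N-tert-butylbenzenesulfinimidoyl chloride should then sulfenylate C3, and syn-elimination of the sulfilimine with a C4 hydrogen (the only β-hydrogens present) restores the C3=C4 enol-ether double bond in conjugation with C2=O. The closest known reaction types are intramolecular Michael ring closures of cyclopentanone enolates to bicyclo[3.2.1]octane-2,8-diones and the one-pot Mukaiyama dehydrogenation of lithium enolates generated by conjugate addition. The six-membered ring C8–C1–C2–C3–C4–C5 closes in a 6-endo-trig (enolendo) mode across the 1,3-positions of the cyclopentanone, which creates the bicyclo[3.2.1]octane and with it the seven-membered ring C1–C7. The only new stereocentre, quaternary C5, is controlled by C1: the three-carbon bridge can span C1 and C5 only on the face that carries the acryloyl group, so the allyl group is forced to the opposite face whatever the C5 configuration of 14, and the aryl group ends endo and the methyl group exo. The step needs C- over O-alkylation and 1,4- over 1,2-attack, which the soft enone terminus, the reversibility of oxa-Michael addition and the strain of the four-membered alternative should secure, and the bridgehead-flanked C8 ketone of 16 cannot enolise further.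

**Step 10**
Reactants: 16 (1S,5R,6R,7S)-7-Ar-1,3-dimethoxy-6-methyl-5-(prop-2-en-1-yl)bicyclo[3.2.1]oct-3-ene-2,8-dione
Product: 17 (1R,2S,5R,6R,7S)-7-Ar-2-hydroxy-1,3-dimethoxy-6-methyl-5-(prop-2-en-1-yl)bicyclo[3.2.1]oct-3-en-8-one (locants as in 16)
Conditions: NaBH4, CeCl3·7H2O, MeOH, −78 °C
Reagents that add atoms: none
Why: In this Luche 1,2-reduction hydride should attack C2 from the face syn to the C8 bridge because the opposite face is screened by the C6–C7 bridge and its endo aryl group, which gives the (2S) carbinol, while the C8 ketone flanked by two quaternary bridgeheads should react more slowly under the cerium-mediated conditions.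

**Step 11**
Reactants: 17 (1R,2S,5R,6R,7S)-7-Ar-2-hydroxy-1,3-dimethoxy-6-methyl-5-(prop-2-en-1-yl)bicyclo[3.2.1]oct-3-en-8-one
Product: 18 (1R,2S,5R,6R,7S)-2-hydroxy-7-(4-hydroxy-3-methoxyphenyl)-1,3-dimethoxy-6-methyl-5-(prop-2-en-1-yl)bicyclo[3.2.1]oct-3-en-8-one (locants as in 16), the target
Conditions: Bu4NF, AcOH, THF, 0 °C
Reagents that add atoms: none
Why: Fluoride should cleave the aryl silyl ether selectively (Si–F bond formation), with acetic acid buffering the phenoxide so that the enol ether and the β-hydroxy ketone are not disturbed.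

**Compound list**

1 | 4-bromo-2-methoxyphenol | COc1cc(Br)ccc1O | starting material
2 | (4-bromo-2-methoxyphenoxy)tri(propan-2-yl)silane | COc1cc(Br)ccc1O[Si](C(C)C)(C(C)C)C(C)C | intermediate
3 | (4S)-4-[(tert-butyldimethylsilyl)oxy]cyclopent-2-en-1-one | O=C1C=C[C@@H](O[Si](C)(C)C(C)(C)C)C1 | starting material
4 | [3-methoxy-4-(triisopropylsilyloxy)phenyl]magnesium bromide | COc1cc([Mg]Br)ccc1O[Si](C(C)C)(C(C)C)C(C)C | intermediate (not isolated)
5 | (3R,4S)-4-[(tert-butyldimethylsilyl)oxy]-3-[3-methoxy-4-(triisopropylsilyloxy)phenyl]cyclopentan-1-one | O=C1C[C@H](c2ccc(O[Si](C(C)C)(C(C)C)C(C)C)c(OC)c2)[C@@H](O[Si](C)(C)C(C)(C)C)C1 | intermediate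
6 | (4S)-4-[3-methoxy-4-(triisopropylsilyloxy)phenyl]cyclopent-2-en-1-one | O=C1C[C@H](c2ccc(O[Si](C(C)C)(C(C)C)C(C)C)c(OC)c2)C=C1 | intermediate
7 | lithium (3R,4S)-4-[3-methoxy-4-(triisopropylsilyloxy)phenyl]-3-methylcyclopent-1-en-1-olate | C1[C@H](c2ccc(O[Si](C(C)C)(C(C)C)C(C)C)c(OC)c2)[C@@H](C)C=C1O[Li] | intermediate (not isolated)
8 | (2S,3R,4S)-4-[3-methoxy-4-(triisopropylsilyloxy)phenyl]-3-methyl-2-(prop-2-en-1-yl)cyclopentan-1-one | C=CC[C@@H]1C(=O)C[C@H](c2ccc(O[Si](C(C)C)(C(C)C)C(C)C)c(OC)c2)[C@H]1C | intermediate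
9 | methyl 2,2-dimethoxypropanoate | COC(=O)C(C)(OC)OC | starting material
10 | (2S,3R,4R,5S)-2-(2,2-dimethoxypropanoyl)-3-[3-methoxy-4-(triisopropylsilyloxy)phenyl]-4-methyl-5-(prop-2-en-1-yl)cyclopentan-1-one (diketo form) | C=CC[C@@H]1C(=O)[C@@H](C(=O)C(C)(OC)OC)[C@H](c2ccc(O[Si](C(C)C)(C(C)C)C(C)C)c(OC)c2)[C@H]1C | intermediate
11 | potassium enolate of 10 (ring O–C=C enolate, other centres as in 10) | C=CC[C@@H]1C([O-])=C(C(=O)C(C)(OC)OC)[C@H](c2ccc(O[Si](C(C)C)(C(C)C)C(C)C)c(OC)c2)[C@H]1C.[K+] | intermediate (not isolated)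
12 | (2S,3S,4R,5S)-2-(2,2-dimethoxypropanoyl)-2-hydroxy-3-[3-methoxy-4-(triisopropylsilyloxy)phenyl]-4-methyl-5-(prop-2-en-1-yl)cyclopentan-1-one | C=CC[C@@H]1C(=O)[C@](O)(C(=O)C(C)(OC)OC)[C@H](c2ccc(O[Si](C(C)C)(C(C)C)C(C)C)c(OC)c2)[C@H]1C | intermediate
13 | (2S,3S,4R,5S)-2-(2,2-dimethoxypropanoyl)-2-methoxy-3-[3-methoxy-4-(triisopropylsilyloxy)phenyl]-4-methyl-5-(prop-2-en-1-yl)cyclopentan-1-one | C=CC[C@@H]1C(=O)[C@](OC)(C(=O)C(C)(OC)OC)[C@H](c2ccc(O[Si](C(C)C)(C(C)C)C(C)C)c(OC)c2)[C@H]1C | intermediate
14 | (2S,3S,4R,5S)-2-methoxy-2-(2-methoxyprop-2-enoyl)-3-[3-methoxy-4-(triisopropylsilyloxy)phenyl]-4-methyl-5-(prop-2-en-1-yl)cyclopentan-1-one | C=CC[C@@H]1C(=O)[C@](OC)(C(=O)C(OC)=C)[C@H](c2ccc(O[Si](C(C)C)(C(C)C)C(C)C)c(OC)c2)[C@H]1C | intermediate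
15 | lithium C2-enolate of the bicyclic Michael adduct (C2(OLi)=C3(OMe), C4H2; other centres as in 16) | C=CC[C@@]12CC(OC)=C(O[Li])[C@@](OC)(C1=O)[C@H](c1ccc(O[Si](C(C)C)(C(C)C)C(C)C)c(OC)c1)[C@H]2C | intermediate (not isolated)
16 | (1S,5R,6R,7S)-1,3-dimethoxy-7-[3-methoxy-4-(triisopropylsilyloxy)phenyl]-6-methyl-5-(prop-2-en-1-yl)bicyclo[3.2.1]oct-3-ene-2,8-dione | C=CC[C@@]12C=C(OC)C(=O)[C@@](OC)(C1=O)[C@H](c1ccc(O[Si](C(C)C)(C(C)C)C(C)C)c(OC)c1)[C@H]2C | intermediate
17 | (1R,2S,5R,6R,7S)-2-hydroxy-1,3-dimethoxy-7-[3-methoxy-4-(triisopropylsilyloxy)phenyl]-6-methyl-5-(prop-2-en-1-yl)bicyclo[3.2.1]oct-3-en-8-one (locants as in 16) | C=CC[C@@]12C=C(OC)[C@H](O)[C@@](OC)(C1=O)[C@H](c1ccc(O[Si](C(C)C)(C(C)C)C(C)C)c(OC)c1)[C@H]2C | intermediate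
18 | (1R,2S,5R,6R,7S)-2-hydroxy-7-(4-hydroxy-3-methoxyphenyl)-1,3-dimethoxy-6-methyl-5-(prop-2-en-1-yl)bicyclo[3.2.1]oct-3-en-8-one (locants as in 16) | C=CC[C@@]12C=C(OC)[C@H](O)[C@@](OC)(C1=O)[C@H](c1ccc(O)c(OC)c1)[C@H]2C | target

**Step count**

Total steps: 11. Longest linear sequence: 11 (1 → 18; 3 and 9 are purchased).

**Steps most likely to fail, with fallbacks**

Step 9. What may go wrong: base-induced cleavage of the non-enolisable 1,3-diketone, reversal of the Michael addition before the enolate is intercepted, or sluggish sulfenylation of the hindered tetrasubstituted enolate. The fallback sets out from 14 and moves the ring closure into a Lewis-acid manifold with isolated intermediates. TMSOTf and Et3N in CH2Cl2 should convert the C8 ketone into its C5=C8 trimethylsilyl enol ether F1. Catalytic TMSOTf at −78 °C should then trigger an intramolecular Mukaiyama–Michael closure with silyl transfer to give the bicyclic C2 trimethylsilyl enol ether F2, in which the adduct is trapped irreversibly. Saegusa–Ito oxidation (Pd(OAc)2, MeCN) then comes back to the route at 16.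

Step 8. What may go wrong: competing O-silylation of the C8 ketone followed by capture of the C3 oxocarbenium ion or premature cyclisation, or slow ionisation of the α-keto ketal. The fallback sets out from 10 and moves the ketal-to-enol-ether elimination ahead of the C1 oxygenation, where the only enol is the central one of the diketone and cannot reach C3. TMSOTf and iPr2NEt followed by mild aqueous work-up should give the 2-(2-methoxyprop-2-enoyl) diketone F3. KN(SiMe3)2 and the Davis oxaziridine at −78 °C should hydroxylate C1 anti to the aryl group to give the tertiary alcohol F4. Ag2O/MeI methylation then comes back to the route at 14.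

Step 10. What may go wrong: loss of chemoselectivity through competing hydride addition to the strained C8 bridging ketone. The fallback sets out from 16 and replaces selective reduction by exhaustive reduction, selective protection and re-oxidation. Excess NaBH4 with CeCl3·7H2O in MeOH at 0 °C should give the C2,C8-diol F5 (the C8 configuration is immaterial). Et3SiCl and imidazole should silylate only the less hindered allylic C2 hydroxyl to give the C2 triethylsilyl ether F6. Dess–Martin periodinane should oxidise the C8 carbinol to the ketone F7. Bu4NF/AcOH then removes both silyl groups and comes back to the route at 18.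

**Further compounds**

F1 | step 9 | C5=C8 trimethylsilyl enol ether of 14 | C=CCC1=C(O[Si](C)(C)C)[C@](OC)(C(=O)C(OC)=C)[C@H](c2ccc(O[Si](C(C)C)(C(C)C)C(C)C)c(OC)c2)[C@H]1C
F2 | step 9 | bicyclic C2 trimethylsilyl enol ether (C2(OSiMe3)=C3(OMe), C4H2; other centres as in 16) | C=CC[C@@]12CC(OC)=C(O[Si](C)(C)C)[C@@](OC)(C1=O)[C@H](c1ccc(O[Si](C(C)C)(C(C)C)C(C)C)c(OC)c1)[C@H]2C
F3 | step 8 | 2-(2-methoxyprop-2-enoyl)-3-[3-methoxy-4-(triisopropylsilyloxy)phenyl]-4-methyl-5-(prop-2-en-1-yl)cyclopentan-1-one (diketo form, centres as in 10) | C=CC[C@@H]1C(=O)[C@@H](C(=O)C(OC)=C)[C@H](c2ccc(O[Si](C(C)C)(C(C)C)C(C)C)c(OC)c2)[C@H]1C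
F4 | step 8 | 2-hydroxy-2-(2-methoxyprop-2-enoyl)-3-[3-methoxy-4-(triisopropylsilyloxy)phenyl]-4-methyl-5-(prop-2-en-1-yl)cyclopentan-1-one (centres as in 12) | C=CC[C@@H]1C(=O)[C@](O)(C(=O)C(OC)=C)[C@H](c2ccc(O[Si](C(C)C)(C(C)C)C(C)C)c(OC)c2)[C@H]1C
F5 | step 10 | C2,C8-diol from 16 (C2–OH as in 17; C8–OH drawn on the side of the C6–C7 bridge) | C=CC[C@@]12C=C(OC)[C@H](O)[C@@](OC)([C@@H]1O)[C@H](c1ccc(O[Si](C(C)C)(C(C)C)C(C)C)c(OC)c1)[C@H]2C
F6 | step 10 | C2 triethylsilyl ether of diol F5 | C=CC[C@@]12C=C(OC)[C@H](O[Si](CC)(CC)CC)[C@@](OC)([C@@H]1O)[C@H](c1ccc(O[Si](C(C)C)(C(C)C)C(C)C)c(OC)c1)[C@H]2C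
F7 | step 10 | C2 triethylsilyl ether of 17 (C8 ketone restored) | C=CC[C@@]12C=C(OC)[C@H](O[Si](CC)(CC)CC)[C@@](OC)(C1=O)[C@H](c1ccc(O[Si](C(C)C)(C(C)C)C(C)C)c(OC)c1)[C@H]2C
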